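**Assumption:** flavaspidic acid BB has no stereocenters. The C(CH3)2 carbon is not stereogenic and the molecule is achiral, so there is no enantiomer to set. I take 2-methylphloroglucinol (2,4,6-trihydroxytoluene, a commercial feedstock) as the starting aromatic.

## Retrosynthetic overview
- The target is one dearomatized ring (a 2,2-dimethyl acyl-cyclohexanetrione) joined by CH2 to one aromatic ring (a methyl-acylphloroglucinol).
- Key disconnection: the gem-dimethyl triketone ring comes from a single C-methylation, at the ring carbon that already bears CH3. This dearomatizes one ring of the C2-symmetric bisphenol methane **5** and breaks its symmetry.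
- Compound **5** comes from two equivalents of 3-methyl-butyrylphloroglucinol (**3**) and one CH2O.
- Compound **3** comes from 2-methylphloroglucinol (**1**) and butyric acid (**2**).
- No ring is constructed. The alicyclic ring is made by dearomatization in the last step.

## Route

**Step 1**
Reactants: **1** 2-methylphloroglucinol; **2** butyric acid
Product: **3** 2,4,6-trihydroxy-3-methylbutyrophenone
Conditions: BF3·OEt2 (neat or in excess), 80–90 °C, 2 h, then aqueous workup
Reagents that add atoms: butyric acid, CCCC(=O)O
Why: BF3-mediated Friedel–Crafts acylation of an electron-rich phloroglucinol. The two free ring positions of **1** are equivalent, so a single regioisomer forms, and the chelated ketone deactivates the ring toward a second acylation.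

**Step 2**
Reactants: **3** (2 equiv); **4** formaldehyde (1 equiv)
Product: **5** 5,5'-methylenebis(2,4,6-trihydroxy-3-methylbutyrophenone)
Conditions: 37% aq. HCHO (0.5 equiv relative to **3**), aq. NaOH (cat.–1 equiv), MeOH/H2O, 25 °C, 12 h, then acidify with HCl
Reagents that add atoms: formaldehyde, C=O
Why: base-mediated hydroxymethylation of the phenolate gives an o-quinone methide, which is trapped by a second phenolate (Baeyer-type bisphenol methane formation). Because **3** has only one free ring carbon, no oligomers can form and the product is the symmetric dimer **5**. No stereocenter is created.

**Step 3**
Reactants: **5**; **6** iodomethane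
Product: **7** flavaspidic acid BB (target)
Conditions: NaOMe (2.5 equiv), MeI (1.0 equiv, added slowly), MeOH, 0 °C to 25 °C, 6 h; quench with aq. HCl
Reagents that add atoms: iodomethane, CI
Why: Proposed new method: this is a desymmetrizing dearomative C-methylation of a C2-symmetric bisphenol methane. The closest known reaction is the MeI/NaOMe C-methylation of acylphloroglucinols that gives gem-dimethyl triketones in leptospermone-type syntheses. The two C-CH3 carbons of **5** are equivalent, and the best C-nucleophilic site on each ring is the unhindered carbon bearing CH3, flanked by two phenoxides. The alternative sites (C-acyl, C-CH2Ar) are deactivated or hindered. Protic MeOH favors C- over O-alkylation. Once one ring is gem-dimethylated it becomes a strongly acidic acyl-triketone (pKa about 4), and its anion lowers the nucleophilicity of the remaining ring, which, together with the 1.0 equiv of MeI, limits over-methylation. No stereocenter is formed.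

## Checks performed
- **Structure:** the target has an acyl triketone ring (C(Me)2 flanked by C=O and C–OH), a CH2 bridge, and a 2-methyl-4-butyryl-phloroglucinol ring. Methylation of **5** at one C–CH3 carbon (C23H28O8 + CH3I − HI → C24H30O8) gives exactly this, and the formula matches the target.
- **Atom balance:** Step 1, C7H8O3 + C4H8O2 − H2O → C11H14O4. Step 2, 2 C11H14O4 + CH2O − H2O → C23H28O8. Step 3 is balanced above.
- **Functional-group survival:** the ketones and free phenols survive the base and MeI conditions (phenols are only transiently deprotonated). The aryl ketone is not cleaved at 0–25 °C.
- **Stereochemistry:** there are none to set or scramble. The triketone tautomers interconvert rapidly.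

## Compound list
1 | 2-methylphloroglucinol (2,4,6-trihydroxytoluene) | Cc1c(O)cc(O)cc1O | starting material
2 | butyric acid | CCCC(=O)O | starting material
3 | 2,4,6-trihydroxy-3-methylbutyrophenone | CCCC(=O)c1c(O)cc(O)c(C)c1O | intermediate
4 | formaldehyde | C=O | starting material
5 | 5,5'-methylenebis(2,4,6-trihydroxy-3-methylbutyrophenone) | CCCC(=O)c1c(O)c(Cc2c(O)c(C)c(O)c(C(=O)CCC)c2O)c(O)c(C)c1O | intermediate
6 | iodomethane | CI | starting material
7 | flavaspidic acid BB (target; achiral, no stereocenters) | CCCC(=O)C1=C(O)C(Cc2c(O)c(C)c(O)c(C(=O)CCC)c2O)=C(O)C(C)(C)C1=O | target

**Total steps:** 3. **Longest linear sequence:** 3 (**1** → **3** → **5** → **7**).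

## Three steps most likely to fail
1. **Step 3 (selectivity).** Mono-gem-dimethylation may compete with bis-dearomatization, O-methylation, or methylation at other ring carbons.
   - Fallback: change to a convergent route. Make 4-butyryl-6,6-dimethylcyclohexane-1,3,5-trione from butyrylphloroglucinol with MeI/NaOMe, then couple it with **3** and aqueous HCHO.
2. **Step 2 (methylene bridging).** The reaction may stall at the hydroxymethyl stage, or the bisphenol may undergo retro-addition or give colored quinone-methide by-products.
   - Fallback: make the Mannich base of **3** (HCHO, Me2NH), then heat it with a second equivalent of **3** so that o-quinone methide generation and trapping are separated.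
3. **Step 1 (acylation).** BF3/carboxylic acid acylation may give diacylation or low conversion of the electron-rich polyphenol.
   - Fallback: make the tributyrate ester of **1** and carry out an AlCl3 Fries rearrangement. Alternatively, use a Hoesch reaction with butyronitrile, ZnCl2 and HCl.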